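32.8 min is the number to carry. The blue run, at 70 °C, lost target from 52% at 3.00 min to 43% at 12.0 min. Read as an apparent first-order decay, that gives a drain half-life of target, a reading that carries the scatter of its two points.

| flask | starting material | partner | protic impurity | temperature | remark | time |
|---|---|---|---|---|---|---|
| amber | 1.5 M | 0.68 M | 0.45 M | 45 °C | run made earlier |  |
| blue | 1.5 M | 2.7 M | 0.45 M | 70 °C | run made earlier |  |
| east | 1.5 M | 1.35 M | 0.450 M |  | at 90 °C until 10 min, from then on at 50 °C | 20 min |
| north-west | 1.5 M | 1.35 M | 0.450 M | 70 °C |  | 20 min |
| north-east | 1.5 M | 1.35 M | 0.450 M | 90 °C |  | 20 min |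
| north | 1.5 M | 1.35 M | 0.450 M | 50 °C |  | 20 min |

- amber (time / min: target / %, starting material / %): 5.00: 11, 86; 10.0: 17, 75; 15.0: 20, 67; 20.0: 22, 62; 30.0: 29, 57; 40.0: 28, 55
- blue (time / min: target / %, starting material / %): 0.667: 29, 64; 2.00: 50, 41; 3.00: 52, 35; 5.00: 48, 31; 8.00: 47, 26; 10.0: 44, 27; 12.0: 43, 24

(standard deviation of a reading: 1.5 percentage points)

1. which flask leads in amount of target, in percent of the starting material charged ("all alike" within 1.5 percentage points) (east / north-west / north-east / north / all alike)
2. how much target is there at the end, in percent of the starting material charged: east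
3. how much target is there at the end, in percent of the starting material charged: north-west
4. how much target is there at the end, in percent of the starting material charged: north-east
5. how much target is there at the end, in percent of the starting material charged: north

- the analysis behind the earlier runs scatters by 1.5 percentage points, standard deviation
- a reading of starting material is of its free form alone

1. Slope. Per unit of [partner], starting material falls 4.85 times as fast at first in blue, at 70 °C, as in amber, at 45 °C. My assumption is that the drain speeds up in step with this. Stepping from 70 °C to 90 °C, or down to 50 °C, then gives a factor 3.54, so the drain half-life is 9.27 min at 90 °C and 116 min at 50 °C.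

2. Level. The [partner] charged here is twice amber's and half blue's, so I take the mean of amber's top reading and blue's peak as the level target climbs to: 40.5%.

3. Knee. Blue's highest target reading stands at 3.00 min, earlier than 20 min. That is blue's knee, not one read from the new flasks; I assume for simplicity that the drain counts from time zero.

4. Fall. My reckoning at 20 min gives 9.08% in north-east, 26.5% in north-west, 18.1% in east and 35.9% in north. In this reckoning north leads.

5. Forecast. The forecast differs: it puts north-west first, with 34% for east, 40% for north-west, 31% for north-east and 36% for north, holding that at the hot end “the reaction is fast but target loss is worst”.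

6. Result. north leads, with 43.5%; north-west gives 24.2%, east 18.5% and north-east 7.41%.

    starting material + partner ⇌ target (K = 0.350 M⁻¹, k = 0.0170 M⁻¹ s⁻¹, Ea = 68.0 kJ mol⁻¹, ΔH = −45.0 kJ mol⁻¹)
    starting material + partner ⇌ isomer of the product (K = 1.90 M⁻¹, k = 0.00150 M⁻¹ s⁻¹, Ea = 67.0 kJ mol⁻¹, ΔH = 23.0 kJ mol⁻¹)
    starting material + protic impurity → quenched substrate (k = 0.00740 M⁻¹ s⁻¹, Ea = 65.0 kJ mol⁻¹)
    (constants at 90 °C)

In north, target rose from 36.5% at 10.0 min to 43.5% at 20.0 min, so my assumption of a drain from time zero fails there. In north-west, target went from 28.9% at 10.0 min to 24.2% at 20.0 min, a drain half-life of 39.1 min. In north-east, the forward step to isomer of the product starts by using partner at 0.088 of the rate of the forward step to target, yet at 20.0 min isomer stands at 33.9% against 7.41% of target: kinetic against thermodynamic control. Run the north-east flask at 105 °C and the scaling gives a drain half-life of 3.59 min, hence 0.852% at 20 min; that flask holds 3.20%.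

The data come from a simulation with made-up constants; noise was put on by code.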